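**Retrosynthetic overview**

- Numbering follows the labdane skeleton (ring A: C1–C5, C10; ring B: C5–C10; C17 on C8; side chain C11–C16). Late disconnections: malonate half ester ⇒ dienol 20 + Meldrum's acid; C13=C14–C15 ⇒ terminal alkyne 18 (syn-carboalumination, formaldehyde); C17–C8 ⇒ enol triflate 16; C9–C11 ⇒ enone 11 + iodide 12.
- Ring B of 11 is never closed as a six-membered ring. The monocyclic diazoketone 9 first closes a cyclopentanone (C5, C7, C8, C9, C10) fused to a cyclopropane (C5, C6, C7) by carbene addition to the exocyclic C5=C6 bond; acid then cuts the shared C5–C7 bond, C6 is inserted, and the five-membered ring expands to ring B.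
- Enabling feature: in ring B the unsubstituted CH2 C6 lies between C7 (α to the latent C8 carbonyl) and the ring-fusion carbon C5, which is flanked by the quaternary carbons C4 and C10. Cleavage of C5–C7 is therefore the only path to a tertiary cation, and it leaves the C6=C7–C8=O enone from which the C7=C8 double bond is later fixed without positional isomers.
- Ring and stereocentre order: ring A is bought (1); C10 is set by palladium-catalysed asymmetric allylation (step 2); cyclopentanone + cyclopropane, then ring B (step 6); C5 and C9 follow from C10 under thermodynamic control; the E side-chain alkene comes last.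

Key step: step 6

Assumption: the (R)-enantiomer of t-BuPHOX is taken to induce the mirror-image configuration of the established (S)-ligand/(S)-ketone pairing, and (4-iodobut-1-yn-1-yl)trimethylsilane is taken as a purchasable reagent.

Step 1
Reactants: 1 2,2,6-trimethylcyclohexan-1-one; 2 allyl chloroformate
Product: 3 prop-2-en-1-yl 2,6,6-trimethylcyclohex-1-en-1-yl carbonate
Conditions: LiN(SiMe3)2, THF, −78 → 0 °C; then 2, −78 → 23 °C
Reagents that add atoms: none
Why: The ketone has only one enolisable position, so its lithium enolate forms regiospecifically and is O-acylated by the chloroformate (enol carbonate formation); no stereocentre is formed.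

Step 2
Reactants: 3 prop-2-en-1-yl 2,6,6-trimethylcyclohex-1-en-1-yl carbonate
Product: 4 (2R)-2,6,6-trimethyl-2-(prop-2-en-1-yl)cyclohexan-1-one
Conditions: Pd2(dba)3 (2.5 mol%), (R)-t-BuPHOX (6.25 mol%), THF, 25 °C
Reagents that add atoms: none
Why: Palladium-catalysed decarboxylative asymmetric allylic alkylation (Tsuji allylation): zerovalent palladium ionises the allyl carbonate, CO2 is lost, and enolate–allyl coupling inside the chiral PHOX complex creates the quaternary centre C10, whose configuration is set by the ligand enantiomer.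

Step 3
Reactants: 4 (2R)-2,6,6-trimethyl-2-(prop-2-en-1-yl)cyclohexan-1-one
Product: 6 (1R)-1,3,3-trimethyl-2-methylidene-1-(prop-2-en-1-yl)cyclohexane, via silyl carbinol 5 (not isolated)
Conditions: Me3SiCH2Li, THF, 0 → 23 °C; H2O work-up; then KH, THF, 60 °C
Reagents that add atoms: (trimethylsilyl)methyllithium, [Li]C[Si](C)(C)C
Why: Peterson olefination: the ketone cannot enolise, so the organolithium can only add to the carbonyl, and syn-elimination of silanolate from the potassium alkoxide gives the exocyclic methylene (C6); the carbinol centre is formed and destroyed and C10 is untouched.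

Step 4
Reactants: 6 (1R)-1,3,3-trimethyl-2-methylidene-1-(prop-2-en-1-yl)cyclohexane
Product: 7 1-[(1R)-1,3,3-trimethyl-2-methylidenecyclohexyl]propan-2-one
Conditions: PdCl2 (10 mol%), CuCl, O2 (1 atm), DMF/H2O 7:1, 23 °C
Reagents that add atoms: water, O (source of the carbonyl oxygen; O2 is the terminal oxidant)
Why: Tsuji–Wacker oxidation: Markovnikov hydroxypalladation of the monosubstituted alkene and β-hydride elimination give the methyl ketone, while the 1,1-disubstituted alkene between two quaternary carbons is too hindered to react and has no allylic hydrogen through which it could migrate.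

Step 5
Reactants: 7 1-[(1R)-1,3,3-trimethyl-2-methylidenecyclohexyl]propan-2-one
Product: 9 1-diazo-3-[(1R)-1,3,3-trimethyl-2-methylidenecyclohexyl]propan-2-one, via trifluoroacetyl diketone 8 (not isolated)
Conditions: LiN(SiMe3)2, THF, −78 °C; CF3CO2CH2CF3; then MeSO2N3, Et3N, H2O, MeCN, 23 °C
Reagents that add atoms: 2,2,2-trifluoroethyl trifluoroacetate, O=C(OCC(F)(F)F)C(F)(F)F (trifluoroacetyl group of 8); methanesulfonyl azide, CS(=O)(=O)N=[N+]=[N-] (diazo nitrogens of 9)
Why: Detrifluoroacetylative (Regitz-type) diazo transfer: kinetic deprotonation occurs at the methyl group because the CH2 is neopentylic, Claisen acylation gives the trifluoroacetyl diketone, and diazo transfer from the sulfonyl azide with loss of the trifluoroacetyl group gives the diazomethyl ketone.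

Step 6
Reactants: 9 1-diazo-3-[(1R)-1,3,3-trimethyl-2-methylidenecyclohexyl]propan-2-one
Product: 11 (4aS,8aR)-5,5,8a-trimethyl-4a,5,6,7,8,8a-hexahydronaphthalen-2(1H)-one, via tricyclic cyclopropyl ketone 10 (not isolated)
Conditions: Rh2(OAc)4 (1 mol%), CH2Cl2, 23 °C, slow addition of 9; then TsOH·H2O, PhMe, 90 °C
Reagents that add atoms: none
Why: Rh2(OAc)4 turns the diazomethyl ketone into an electrophilic rhodium carbene whose carbon (C7) adds across the exocyclic C5=C6 bond, the standard intramolecular cyclopropanation of 1-diazohex-5-en-2-ones to bicyclo[3.1.0]hexan-2-ones; this [2+1] addition closes the cyclopentanone C5–C7–C8–C9–C10 through the new bond C7–C5 and the cyclopropane through C7–C6, cis-fused because the C9–C8 tether from C10 reaches only one face of the alkene. Protonation of the carbonyl of 10 by TsOH then breaks the bond C5–C7 shared by the two small rings, because only this cleavage leaves a tertiary cation (C5, between the quaternary C4 and C10) next to the C7=C8 enol, so that C6 is inserted between C5 and C7 and the five-membered ring becomes the six-membered ring B (closest known reaction type: the acid-catalysed ring expansion of 5-alkylbicyclo[3.1.0]hexanones to cyclohexenones, as in thujone to carvotanacetone or sabina ketone to 4-isopropylcyclohex-2-enone). Loss of H6 gives the C5=C6–C7=C8 dienol, which should ketonise under the equilibrating acid to the conjugated enone with the new hydrogen on C5 trans to the C10 methyl, the more stable ring fusion of a 4,4,10-trimethyldecalin, so C5 is set under thermodynamic control by C10 while the two temporary stereocentres of 10 (C5, C7) are erased. The step needs cyclopropanation to beat 1,5 C–H insertion, which the electron-rich 1,1-disubstituted alkene held five atoms from an acceptor-only carbene secures, and it needs cleavage of the internal and not the external cyclopropane bond, which the fully substituted C5 against the primary C6 secures. No second alkene or nucleophile is present that could intercept the C5 cation.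

Step 7
Reactants: 11 (4aS,8aR)-5,5,8a-trimethyl-4a,5,6,7,8,8a-hexahydronaphthalen-2(1H)-one; 12 (4-iodobut-1-yn-1-yl)trimethylsilane
Product: 14 (1R,4aS,8aS)-5,5,8a-trimethyl-1-[4-(trimethylsilyl)but-3-yn-1-yl]-4a,5,6,7,8,8a-hexahydronaphthalen-2(1H)-one, via C1 epimer 13 (not isolated)
Conditions: LiN(i-Pr)2, THF, −78 °C; 12, DMPU, −78 → −20 °C; then DBU, PhMe, 80 °C
Reagents that add atoms: none
Why: Kinetic α′-deprotonation of the cross-conjugated enone can only occur at C9 (the other α-carbon is vinylic), SN2 alkylation by the primary iodide installs C11–C14, and DBU equilibrates C9 through the enol to the epimer with the side chain equatorial and cis to the C10 methyl (thermodynamic control, the usual preference of 2-alkylcyclohexanones).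

Step 8
Reactants: 14 (1R,4aS,8aS)-5,5,8a-trimethyl-1-[4-(trimethylsilyl)but-3-yn-1-yl]-4a,5,6,7,8,8a-hexahydronaphthalen-2(1H)-one
Product: 16 (1R,4aS,8aS)-5,5,8a-trimethyl-1-[4-(trimethylsilyl)but-3-yn-1-yl]-1,4,4a,5,6,7,8,8a-octahydronaphthalen-2-yl trifluoromethanesulfonate, via lithium enolate 15 (not isolated)
Conditions: LiBH(s-Bu)3, THF, −78 °C; then PhNTf2, −78 → 0 °C
Reagents that add atoms: lithium tri-sec-butylborohydride, [Li+].CCC(C)[BH-](C(C)CC)C(C)CC (lithium of 15); N-phenylbis(trifluoromethanesulfonimide), O=S(=O)(N(c1ccccc1)S(=O)(=O)C(F)(F)F)C(F)(F)F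
Why: Conjugate (1,4) hydride reduction of the β-unsubstituted cyclohexenone by the hindered borohydride gives the C7=C8 lithium enolate regiospecifically, and O-sulfonylation with PhNTf2 traps it as the enol triflate (reductive enolate trapping); C9 is no longer enolisable afterwards and keeps its configuration.

Step 9
Reactants: 16 (1R,4aS,8aS)-5,5,8a-trimethyl-1-[4-(trimethylsilyl)but-3-yn-1-yl]-1,4,4a,5,6,7,8,8a-octahydronaphthalen-2-yl trifluoromethanesulfonate
Product: 17 trimethyl{4-[(1S,4aS,8aS)-2,5,5,8a-tetramethyl-1,4,4a,5,6,7,8,8a-octahydronaphthalen-1-yl]but-1-yn-1-yl}silane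
Conditions: MeMgBr, Fe(acac)3 (5 mol%), THF/NMP, −30 → 0 °C
Reagents that add atoms: methylmagnesium bromide, C[Mg]Br
Why: Iron-catalysed Kumada-type cross-coupling of an alkenyl triflate with a methyl Grignard reagent replaces OTf by the C17 methyl with the double bond held at C7=C8; the alkynylsilane is inert.

Step 10
Reactants: 17 trimethyl{4-[(1S,4aS,8aS)-2,5,5,8a-tetramethyl-1,4,4a,5,6,7,8,8a-octahydronaphthalen-1-yl]but-1-yn-1-yl}silane
Product: 18 (1S,4aS,8aS)-1-(but-3-yn-1-yl)-2,5,5,8a-tetramethyl-1,4,4a,5,6,7,8,8a-octahydronaphthalene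
Conditions: K2CO3, MeOH, 23 °C
Reagents that add atoms: none
Why: Methoxide-induced protodesilylation of the alkynylsilane frees the terminal alkyne without touching the trisubstituted ring alkene.

Step 11
Reactants: 18 (1S,4aS,8aS)-1-(but-3-yn-1-yl)-2,5,5,8a-tetramethyl-1,4,4a,5,6,7,8,8a-octahydronaphthalene
Product: 20 (2E)-3-methyl-5-[(1S,4aS,8aS)-2,5,5,8a-tetramethyl-1,4,4a,5,6,7,8,8a-octahydronaphthalen-1-yl]pent-2-en-1-ol, via alkenylalane 19 (not isolated)
Conditions: Me3Al, Cp2ZrCl2 (20 mol%), CH2Cl2, 0 → 23 °C; then n-BuLi, THF, −78 °C; (CH2O)n, −78 → 23 °C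
Reagents that add atoms: trimethylaluminium, C[Al](C)C; formaldehyde (from paraformaldehyde), C=O
Why: Zirconium-catalysed carboalumination of a terminal alkyne (Negishi carboalumination) adds methyl and aluminium syn with the methyl on the internal carbon, and the derived alkenylalanate is hydroxymethylated by formaldehyde with retention, so the C13=C14 alkene is E by the syn-addition mechanism.

Step 12
Reactants: 20 (2E)-3-methyl-5-[(1S,4aS,8aS)-2,5,5,8a-tetramethyl-1,4,4a,5,6,7,8,8a-octahydronaphthalen-1-yl]pent-2-en-1-ol; 21 2,2-dimethyl-1,3-dioxane-4,6-dione (Meldrum's acid)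
Product: 22 3-{[(2E)-3-methyl-5-[(1S,4aS,8aS)-2,5,5,8a-tetramethyl-1,4,4a,5,6,7,8,8a-octahydronaphthalen-1-yl]pent-2-en-1-yl]oxy}-3-oxopropanoic acid (CNP0279336.1)
Conditions: PhMe, 90 °C
Reagents that add atoms: none
Why: Thermal acylation of the allylic alcohol by Meldrum's acid (ring opening at an acyl carbon with loss of acetone) gives the malonic acid monoester directly, with no stereocentre or alkene affected.

**Compound list**

1 | 2,2,6-trimethylcyclohexan-1-one (racemic) | CC1CCCC(C)(C)C1=O | starting material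
2 | allyl chloroformate | C=CCOC(=O)Cl | starting material
3 | prop-2-en-1-yl 2,6,6-trimethylcyclohex-1-en-1-yl carbonate | C=CCOC(=O)OC1=C(C)CCCC1(C)C | intermediate
4 | (2R)-2,6,6-trimethyl-2-(prop-2-en-1-yl)cyclohexan-1-one | O=C1C(C)(C)CCC[C@]1(C)CC=C | intermediate
5 | (2R)-2,6,6-trimethyl-2-(prop-2-en-1-yl)-1-[(trimethylsilyl)methyl]cyclohexan-1-ol (both carbinol epimers) | C[Si](C)(C)CC1(O)C(C)(C)CCC[C@]1(C)CC=C | intermediate
6 | (1R)-1,3,3-trimethyl-2-methylidene-1-(prop-2-en-1-yl)cyclohexane | C=C1C(C)(C)CCC[C@]1(C)CC=C | intermediate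
7 | 1-[(1R)-1,3,3-trimethyl-2-methylidenecyclohexyl]propan-2-one | C=C1C(C)(C)CCC[C@]1(C)CC(C)=O | intermediate
8 | 1,1,1-trifluoro-5-[(1R)-1,3,3-trimethyl-2-methylidenecyclohexyl]pentane-2,4-dione | C=C1C(C)(C)CCC[C@]1(C)CC(=O)CC(=O)C(F)(F)F | intermediate
9 | 1-diazo-3-[(1R)-1,3,3-trimethyl-2-methylidenecyclohexyl]propan-2-one | C=C1C(C)(C)CCC[C@]1(C)CC(=O)C=[N+]=[N-] | intermediate
10 | (1R,3S,6R)-6,10,10-trimethyltricyclo[4.4.0.0^1,3]decan-4-one (cyclopropane CH2 cis to the angular methyl) | O=C1C[C@@]2(C)CCCC(C)(C)[C@]23C[C@H]13 | intermediate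
11 | (4aS,8aR)-5,5,8a-trimethyl-4a,5,6,7,8,8a-hexahydronaphthalen-2(1H)-one | O=C1C=C[C@H]2C(C)(C)CCC[C@]2(C)C1 | intermediate
12 | (4-iodobut-1-yn-1-yl)trimethylsilane | C[Si](C)(C)C#CCCI | starting material
13 | (1S,4aS,8aS)-5,5,8a-trimethyl-1-[4-(trimethylsilyl)but-3-yn-1-yl]-4a,5,6,7,8,8a-hexahydronaphthalen-2(1H)-one | O=C1C=C[C@H]2C(C)(C)CCC[C@]2(C)[C@@H]1CCC#C[Si](C)(C)C | intermediate
14 | (1R,4aS,8aS)-5,5,8a-trimethyl-1-[4-(trimethylsilyl)but-3-yn-1-yl]-4a,5,6,7,8,8a-hexahydronaphthalen-2(1H)-one | O=C1C=C[C@H]2C(C)(C)CCC[C@]2(C)[C@H]1CCC#C[Si](C)(C)C | intermediate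
15 | lithium (1R,4aS,8aS)-5,5,8a-trimethyl-1-[4-(trimethylsilyl)but-3-yn-1-yl]-1,4,4a,5,6,7,8,8a-octahydronaphthalen-2-olate | [Li+].[O-]C1=CC[C@H]2C(C)(C)CCC[C@]2(C)[C@H]1CCC#C[Si](C)(C)C | intermediate
16 | (1R,4aS,8aS)-5,5,8a-trimethyl-1-[4-(trimethylsilyl)but-3-yn-1-yl]-1,4,4a,5,6,7,8,8a-octahydronaphthalen-2-yl trifluoromethanesulfonate | O=S(=O)(OC1=CC[C@H]2C(C)(C)CCC[C@]2(C)[C@H]1CCC#C[Si](C)(C)C)C(F)(F)F | intermediate
17 | trimethyl{4-[(1S,4aS,8aS)-2,5,5,8a-tetramethyl-1,4,4a,5,6,7,8,8a-octahydronaphthalen-1-yl]but-1-yn-1-yl}silane | CC1=CC[C@H]2C(C)(C)CCC[C@]2(C)[C@H]1CCC#C[Si](C)(C)C | intermediate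
18 | (1S,4aS,8aS)-1-(but-3-yn-1-yl)-2,5,5,8a-tetramethyl-1,4,4a,5,6,7,8,8a-octahydronaphthalene | CC1=CC[C@H]2C(C)(C)CCC[C@]2(C)[C@H]1CCC#C | intermediate
19 | dimethyl{(1E)-2-methyl-4-[(1S,4aS,8aS)-2,5,5,8a-tetramethyl-1,4,4a,5,6,7,8,8a-octahydronaphthalen-1-yl]but-1-en-1-yl}alumane | CC1=CC[C@H]2C(C)(C)CCC[C@]2(C)[C@H]1CC/C(C)=C/[Al](C)C | intermediate
20 | (2E)-3-methyl-5-[(1S,4aS,8aS)-2,5,5,8a-tetramethyl-1,4,4a,5,6,7,8,8a-octahydronaphthalen-1-yl]pent-2-en-1-ol (labda-7,13E-dien-15-ol) | CC1=CC[C@H]2C(C)(C)CCC[C@]2(C)[C@H]1CC/C(C)=C/CO | intermediate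
21 | 2,2-dimethyl-1,3-dioxane-4,6-dione (Meldrum's acid) | CC1(C)OC(=O)CC(=O)O1 | starting material
22 | 3-{[(2E)-3-methyl-5-[(1S,4aS,8aS)-2,5,5,8a-tetramethyl-1,4,4a,5,6,7,8,8a-octahydronaphthalen-1-yl]pent-2-en-1-yl]oxy}-3-oxopropanoic acid (CNP0279336.1) | CC1=CC[C@H]2C(C)(C)CCC[C@]2(C)[C@H]1CC/C(C)=C/COC(=O)CC(=O)O | target

**Step count**

Total steps: 12. Longest linear sequence: 12 steps (1 → 22); compounds 2, 12 and 21 are purchased.

**Three steps most likely to fail**

Step 6. The carbene may insert into the C–H bonds of the ring CH2 or the methyl group next to C10 instead of adding to the hindered alkene. In the acid stage the C5 cation may suffer a 1,2-methyl shift from C4 or C10, or the enone may stop at the unconjugated isomer. The fallback is a Saegusa–Ito one-carbon ring expansion, which still makes ring B from a cyclopentanone. It sets out from 4. Tsuji–Wacker oxidation (PdCl2, CuCl, O2, DMF/H2O) should give (6R)-2,2,6-trimethyl-6-(2-oxopropyl)cyclohexan-1-one F1. Aldol condensation (KOH, xylenes, 110 °C) should give (7aR)-4,4,7a-trimethyl-1,4,5,6,7,7a-hexahydro-2H-inden-2-one F2. Li/NH3 reduction with trapping of the regiodefined enolate by Me3SiCl/Et3N should give trimethyl{[(7aR)-4,4,7a-trimethyl-3a,4,5,6,7,7a-hexahydro-1H-inden-2-yl]oxy}silane F3. Simmons–Smith cyclopropanation (Et2Zn, CH2I2) should give trimethyl{[(6R)-6,10,10-trimethyltricyclo[4.4.0.0^2,4]decan-4-yl]oxy}silane F4. FeCl3 in DMF followed by NaOAc in MeOH opens the shared cyclopropane bond and eliminates HCl to the cyclohexenone, and DBU equilibrates the ring fusion to the trans isomer. The route is rejoined at 11.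

Step 7. SN2 attack at the enolate carbon next to the quaternary C10 is slow, so E2 elimination of the homopropargylic iodide by the basic enolate, proton transfer and over-alkylation may take over. The fallback uses a fast allylic electrophile and builds the alkyne later. It sets out from 11. LiN(i-Pr)2, then allyl bromide, then DBU should give (1R,4aS,8aS)-5,5,8a-trimethyl-1-(prop-2-en-1-yl)-4a,5,6,7,8,8a-hexahydronaphthalen-2(1H)-one F5. LiBH(s-Bu)3 then PhNTf2 should give (1R,4aS,8aS)-5,5,8a-trimethyl-1-(prop-2-en-1-yl)-1,4,4a,5,6,7,8,8a-octahydronaphthalen-2-yl trifluoromethanesulfonate F6. MeMgBr with Fe(acac)3 should give (1S,4aS,8aS)-2,5,5,8a-tetramethyl-1-(prop-2-en-1-yl)-1,4,4a,5,6,7,8,8a-octahydronaphthalene F7. Hydroboration of the terminal alkene with 9-BBN and NaOH/H2O2 oxidation should give 3-[(1S,4aS,8aS)-2,5,5,8a-tetramethyl-1,4,4a,5,6,7,8,8a-octahydronaphthalen-1-yl]propan-1-ol F8. Dess–Martin oxidation should give 3-[(1S,4aS,8aS)-2,5,5,8a-tetramethyl-1,4,4a,5,6,7,8,8a-octahydronaphthalen-1-yl]propanal F9. Ohira–Bestmann homologation (dimethyl (1-diazo-2-oxopropyl)phosphonate, K2CO3, MeOH) then gives the terminal alkyne, and the route is rejoined at 18.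

Step 3. The silylmethyl nucleophile may fail to add to a carbonyl flanked by two quaternary carbons, or the adduct may revert to ketone on heating with KH. The fallback uses the smallest carbon nucleophile and a separate dehydration. It sets out from 4. MeLi in Et2O at 0 °C should give (6R)-1,2,2,6-tetramethyl-6-(prop-2-en-1-yl)cyclohexan-1-ol F10. SOCl2 in pyridine at 0 °C dehydrates it toward the methyl group, the only β-hydrogens available. The route is rejoined at 6.

**Further compounds**

F1 | step 6 | (6R)-2,2,6-trimethyl-6-(2-oxopropyl)cyclohexan-1-one | O=C1C(C)(C)CCC[C@]1(C)CC(C)=O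
F2 | step 6 | (7aR)-4,4,7a-trimethyl-1,4,5,6,7,7a-hexahydro-2H-inden-2-one | O=C1C=C2C(C)(C)CCC[C@]2(C)C1
F3 | step 6 | trimethyl{[(7aR)-4,4,7a-trimethyl-3a,4,5,6,7,7a-hexahydro-1H-inden-2-yl]oxy}silane (ring-fusion epimers) | C[Si](C)(C)OC1=CC2C(C)(C)CCC[C@]2(C)C1
F4 | step 6 | trimethyl{[(6R)-6,10,10-trimethyltricyclo[4.4.0.0^2,4]decan-4-yl]oxy}silane (other centres as formed) | C[Si](C)(C)OC12CC1C1C(C)(C)CCC[C@]1(C)C2
F5 | step 7 | (1R,4aS,8aS)-5,5,8a-trimethyl-1-(prop-2-en-1-yl)-4a,5,6,7,8,8a-hexahydronaphthalen-2(1H)-one | O=C1C=C[C@H]2C(C)(C)CCC[C@]2(C)[C@H]1CC=C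
F6 | step 7 | (1R,4aS,8aS)-5,5,8a-trimethyl-1-(prop-2-en-1-yl)-1,4,4a,5,6,7,8,8a-octahydronaphthalen-2-yl trifluoromethanesulfonate | O=S(=O)(OC1=CC[C@H]2C(C)(C)CCC[C@]2(C)[C@H]1CC=C)C(F)(F)F
F7 | step 7 | (1S,4aS,8aS)-2,5,5,8a-tetramethyl-1-(prop-2-en-1-yl)-1,4,4a,5,6,7,8,8a-octahydronaphthalene | CC1=CC[C@H]2C(C)(C)CCC[C@]2(C)[C@H]1CC=C
F8 | step 7 | 3-[(1S,4aS,8aS)-2,5,5,8a-tetramethyl-1,4,4a,5,6,7,8,8a-octahydronaphthalen-1-yl]propan-1-ol | CC1=CC[C@H]2C(C)(C)CCC[C@]2(C)[C@H]1CCCO
F9 | step 7 | 3-[(1S,4aS,8aS)-2,5,5,8a-tetramethyl-1,4,4a,5,6,7,8,8a-octahydronaphthalen-1-yl]propanal | CC1=CC[C@H]2C(C)(C)CCC[C@]2(C)[C@H]1CCC=O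
F10 | step 3 | (6R)-1,2,2,6-tetramethyl-6-(prop-2-en-1-yl)cyclohexan-1-ol (carbinol epimers) | CC1(O)C(C)(C)CCC[C@]1(C)CC=C
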